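**Retrosynthetic overview**
- The target comes from hydrogenolysis of its tri-benzyl precursor (benzyl ester and two benzyl ethers on ring A), which frees the ring-A keto acid under neutral conditions.
- The isocoumarin pyranone is the only ring formed, in the penultimate step: the ring-B benzoic acid ortho C–H is joined to the α-carbon of an α-keto sulfoxonium ylide (α-keto carbenoid, an enolonium-type a2 synthon), then lactonised.
- The ring-A 2-oxoheptyl chain comes from the lateral (toluate) anion of the orsellinate methyl group and a Weinreb amide.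
- The diaryl ether comes from Cu-catalysed coupling of a 5-iodo-orsellinate with methyl 4-methoxysalicylate.
- Order: both benzene rings are bought, then ether, ring-A chain, isocoumarin ring, deprotection.

Assumption: the target has no stereocentre and no stereogenic alkene, so it is achiral and no stereocontrol is needed; ring A is delivered as the open keto acid drawn.

**Step 1**
Reactants: 1 orsellinic acid (2,4-dihydroxy-6-methylbenzoic acid)
Product: 2 benzyl 2,4-bis(benzyloxy)-6-methylbenzoate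
Conditions: BnBr (3.5 equiv), K2CO3 (4 equiv), DMF, rt then 60 °C
Reagents that add atoms: benzyl bromide, BrCc1ccccc1
Why: Williamson-type O-alkylation in which the carboxylate is benzylated first at rt (which stops decarboxylation) and then both phenols, the chelated 2-OH last on warming.

**Step 2**
Reactants: 2 benzyl 2,4-bis(benzyloxy)-6-methylbenzoate
Product: 3 benzyl 4,6-bis(benzyloxy)-3-iodo-2-methylbenzoate
Conditions: NIS (1.05 equiv), TFA (10 mol %), MeCN, 0 °C to rt
Reagents that add atoms: N-iodosuccinimide, O=C1CCC(=O)N1I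
Why: Electrophilic aromatic iodination at the site next to the methyl group, which is para to one benzyloxy group and ortho to the other and less shielded than the site between the two benzyloxy groups.

**Step 3**
Reactants: 3 benzyl 4,6-bis(benzyloxy)-3-iodo-2-methylbenzoate; 4 methyl 2-hydroxy-4-methoxybenzoate
Product: 6 2-[4,6-bis(benzyloxy)-3-(benzyloxycarbonyl)-2-methylphenoxy]-4-methoxybenzoic acid, via diaryl ether methyl ester 5 (not isolated)
Conditions: 4 (1.5 equiv), CuI (20 mol %), picolinic acid (40 mol %), K3PO4 (2.5 equiv), DMSO, 90 °C; then LiOH·H2O (4 equiv), THF/MeOH/H2O, 45 °C; 1 M HCl work-up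
Reagents that add atoms: lithium hydroxide, [Li+].[OH-]
Why: Ullmann-type Cu-catalysed C–O coupling with a picolinate ligand system that tolerates di-ortho-substituted aryl iodides, followed by saponification of only the mono-ortho-substituted methyl ester while the 2,6-disubstituted benzyl ester is sterically protected.

**Step 4**
Reactants: 6 2-[4,6-bis(benzyloxy)-3-(benzyloxycarbonyl)-2-methylphenoxy]-4-methoxybenzoic acid; 7 N-methoxy-N-methylhexanamide
Product: 8 2-[4,6-bis(benzyloxy)-3-(benzyloxycarbonyl)-2-(2-oxoheptyl)phenoxy]-4-methoxybenzoic acid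
Conditions: LDA (commercial solution, 2.4 equiv), THF, −78 °C; then 7 (1.3 equiv), −78 to −30 °C; 1 M HCl quench
Reagents that add atoms: none
Why: Lateral (benzylic) lithiation of the o-toluate ester and Weinreb ketone synthesis, in which the ring-B carboxylate is only deprotonated (and deactivates that ring against Truce–Smiles attack) and the chelated tetrahedral adduct prevents over-addition and premature lactonisation.

**Step 5**
Reactants: 9 trimethylsulfoxonium iodide; 10 hexanoyl chloride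
Product: 12 1-[dimethyl(oxo)-λ6-sulfanylidene]heptan-2-one, via dimethylsulfoxonium methylide 11 (not isolated)
Conditions: 9 (3 equiv), KOtBu (3 equiv), THF, reflux, 2 h; then 10 (1 equiv), 0 °C to rt
Reagents that add atoms: none
Why: C-acylation of the Corey–Chaykovsky ylide, in which a second equivalent of ylide removes the proton to give the stabilised β-keto sulfoxonium ylide.

**Step 6**
Reactants: 8 2-[4,6-bis(benzyloxy)-3-(benzyloxycarbonyl)-2-(2-oxoheptyl)phenoxy]-4-methoxybenzoic acid; 12 1-[dimethyl(oxo)-λ6-sulfanylidene]heptan-2-one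
Product: 14 benzyl 4,6-bis(benzyloxy)-3-[(6-methoxy-1-oxo-3-pentyl-1H-isochromen-8-yl)oxy]-2-(2-oxoheptyl)benzoate, via ortho-acylmethyl keto acid 13 (not isolated)
Conditions: 12 (1.5 equiv), [Cp*RhCl2]2 (4 mol %), AgSbF6 (16 mol %), NaOAc (0.5 equiv), HFIP, 70 °C
Reagents that add atoms: none
Why: Carboxylate-directed Rh(III) C–H activation at the only free ortho position of the ring-B acid, formation of a Rh α-keto carbene from the ylide with loss of DMSO and 1,1-migratory insertion of the aryl group (the ketone α-carbon, normally a nucleophile, acts as acceptor towards the nucleophilic aryl–Rh carbon), then cyclodehydration of the 2-(2-oxoheptyl)benzoic acid to the isocoumarin, a known annulation type for benzoic acids with sulfoxonium ylides, while ring A cannot react because its acid is a hindered benzyl ester with no ortho C–H.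

**Step 7**
Reactants: 14 benzyl 4,6-bis(benzyloxy)-3-[(6-methoxy-1-oxo-3-pentyl-1H-isochromen-8-yl)oxy]-2-(2-oxoheptyl)benzoate
Product: 15 β-collatolic acid (4,6-dihydroxy-3-[(6-methoxy-1-oxo-3-pentyl-1H-isochromen-8-yl)oxy]-2-(2-oxoheptyl)benzoic acid)
Conditions: H2 (1 atm), 10% Pd/C, EtOAc, rt, stopped after uptake of 3 equiv
Reagents that add atoms: none
Why: Hydrogenolysis of the benzyl ester and both benzyl ethers under neutral conditions, where the trisubstituted enol-lactone alkene is reduced much more slowly and the ring-A keto acid is released without acid or heat, so it does not lactonise.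

**Compound list**
1 | orsellinic acid (2,4-dihydroxy-6-methylbenzoic acid) | Cc1cc(O)cc(O)c1C(=O)O | starting material
2 | benzyl 2,4-bis(benzyloxy)-6-methylbenzoate | Cc1cc(OCc2ccccc2)cc(OCc2ccccc2)c1C(=O)OCc1ccccc1 | intermediate
3 | benzyl 4,6-bis(benzyloxy)-3-iodo-2-methylbenzoate | Cc1c(I)c(OCc2ccccc2)cc(OCc2ccccc2)c1C(=O)OCc1ccccc1 | intermediate
4 | methyl 2-hydroxy-4-methoxybenzoate | COC(=O)c1ccc(OC)cc1O | starting material
5 | benzyl 4,6-bis(benzyloxy)-3-[5-methoxy-2-(methoxycarbonyl)phenoxy]-2-methylbenzoate | Cc1c(Oc2cc(OC)ccc2C(=O)OC)c(OCc2ccccc2)cc(OCc2ccccc2)c1C(=O)OCc1ccccc1 | intermediate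
6 | 2-[4,6-bis(benzyloxy)-3-(benzyloxycarbonyl)-2-methylphenoxy]-4-methoxybenzoic acid | Cc1c(Oc2cc(OC)ccc2C(=O)O)c(OCc2ccccc2)cc(OCc2ccccc2)c1C(=O)OCc1ccccc1 | intermediate
7 | N-methoxy-N-methylhexanamide | CCCCCC(=O)N(C)OC | starting material
8 | 2-[4,6-bis(benzyloxy)-3-(benzyloxycarbonyl)-2-(2-oxoheptyl)phenoxy]-4-methoxybenzoic acid | CCCCCC(=O)Cc1c(Oc2cc(OC)ccc2C(=O)O)c(OCc2ccccc2)cc(OCc2ccccc2)c1C(=O)OCc1ccccc1 | intermediate
9 | trimethylsulfoxonium iodide | C[S+](C)(C)=O.[I-] | starting material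
10 | hexanoyl chloride | CCCCCC(Cl)=O | starting material
11 | dimethylsulfoxonium methylide | [CH2-][S+](C)(C)=O | intermediate
12 | 1-[dimethyl(oxo)-λ6-sulfanylidene]heptan-2-one | CCCCCC(=O)C=S(C)(C)=O | intermediate
13 | 2-[4,6-bis(benzyloxy)-3-(benzyloxycarbonyl)-2-(2-oxoheptyl)phenoxy]-4-methoxy-6-(2-oxoheptyl)benzoic acid | CCCCCC(=O)Cc1cc(OC)cc(Oc2c(CC(=O)CCCCC)c(C(=O)OCc3ccccc3)c(OCc3ccccc3)cc2OCc2ccccc2)c1C(=O)O | intermediate
14 | benzyl 4,6-bis(benzyloxy)-3-[(6-methoxy-1-oxo-3-pentyl-1H-isochromen-8-yl)oxy]-2-(2-oxoheptyl)benzoate | CCCCCC(=O)Cc1c(Oc2cc(OC)cc3cc(CCCCC)oc(=O)c23)c(OCc2ccccc2)cc(OCc2ccccc2)c1C(=O)OCc1ccccc1 | intermediate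
15 | β-collatolic acid (achiral) | CCCCCC(=O)Cc1c(Oc2cc(OC)cc3cc(CCCCC)oc(=O)c23)c(O)cc(O)c1C(=O)O | target

**Step count**
Total: 7 steps. Longest linear sequence: 6 steps (1, 2, 3, 4, 6, 7 from orsellinic acid); step 5 is a one-step branch.

**Three steps most likely to fail**

Step 3. The aryl iodide is di-ortho-substituted and electron-rich, and the phenol is chelated and electron-poor, so coupling may be slow and protodeiodination may win. The fallback reverses the roles in the ether formation; it sets out from 3 and comes back at 6. Iodine–magnesium exchange on 3 (i-PrMgCl·LiCl, THF, −20 °C) and B(OMe)3 give benzyl 4,6-bis(benzyloxy)-3-(dimethoxyboranyl)-2-methylbenzoate F1, not isolated. Oxidation with H2O2/aq. NaOH at 0 °C gives benzyl 4,6-bis(benzyloxy)-3-hydroxy-2-methylbenzoate F2. This hindered phenol is then arylated with commercial 2-bromo-4-methoxybenzoic acid (COc1ccc(C(=O)O)c(Br)c1; CuI, Cs2CO3, DMF, 100 °C), an ortho-carboxylate-assisted Ullmann coupling that gives acid 6 directly.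

Step 4. The lithium carboxylate dianion may be poorly soluble, the amide may be enolised, or the benzylic anion may attack ring B (Truce–Smiles). The fallback installs the chain before the ether is made; it sets out from 2 and comes back at 8. Lateral lithiation of 2 (LDA, THF, −78 °C) and acylation with 7 give benzyl 2,4-bis(benzyloxy)-6-(2-oxoheptyl)benzoate F3. Ketalisation ((TMSOCH2)2, cat. TMSOTf, CH2Cl2, −78 to −20 °C) gives benzyl 2,4-bis(benzyloxy)-6-[(2-pentyl-1,3-dioxolan-2-yl)methyl]benzoate F4; the ketal blocks the benzofuran closure that a free ortho-halobenzyl ketone would undergo in the copper step. Iodination (NIS, MeCN, 40 °C, no acid) gives benzyl 4,6-bis(benzyloxy)-3-iodo-2-[(2-pentyl-1,3-dioxolan-2-yl)methyl]benzoate F5. The Cu coupling of step 3 with 4 gives benzyl 4,6-bis(benzyloxy)-3-[5-methoxy-2-(methoxycarbonyl)phenoxy]-2-[(2-pentyl-1,3-dioxolan-2-yl)methyl]benzoate F6, not isolated, and LiOH then gives 2-{4,6-bis(benzyloxy)-3-(benzyloxycarbonyl)-2-[(2-pentyl-1,3-dioxolan-2-yl)methyl]phenoxy}-4-methoxybenzoic acid F7. PPTS in acetone/H2O at 40 °C removes the ketal and gives 8.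

Step 6. The carboxylate is a weak directing group next to a bulky aryloxy substituent, the ylide may O-alkylate the acid, and Lewis acid could close ring A. The fallback uses a stronger N–O directing group and separates C–C bond formation from ring closure; it sets out from 8 and comes back at 14. Amide coupling of 8 (EDC·HCl, HOBt, MeONH2·HCl 1.05 equiv, i-Pr2NEt, CH2Cl2, 0 °C, basic so the ketone is not oximated) gives benzyl 4,6-bis(benzyloxy)-3-[5-methoxy-2-(methoxycarbamoyl)phenoxy]-2-(2-oxoheptyl)benzoate F8. Rh(III)-catalysed C–H acylmethylation with 12 ([Cp*RhCl2]2, AgSbF6, DCE, 60 °C) gives benzyl 4,6-bis(benzyloxy)-3-[5-methoxy-2-(methoxycarbamoyl)-3-(2-oxoheptyl)phenoxy]-2-(2-oxoheptyl)benzoate F9, which is isolated. Warming F9 in AcOH/acetone at 60 °C closes the amide oxygen onto the ketone and expels methoxyamine (acetone keeps it away from the ring-A ketone), giving 14.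

**Further compounds**
F1 | step 3 | benzyl 4,6-bis(benzyloxy)-3-(dimethoxyboranyl)-2-methylbenzoate | Cc1c(B(OC)OC)c(OCc2ccccc2)cc(OCc2ccccc2)c1C(=O)OCc1ccccc1
F2 | step 3 | benzyl 4,6-bis(benzyloxy)-3-hydroxy-2-methylbenzoate | Cc1c(O)c(OCc2ccccc2)cc(OCc2ccccc2)c1C(=O)OCc1ccccc1
F3 | step 4 | benzyl 2,4-bis(benzyloxy)-6-(2-oxoheptyl)benzoate | CCCCCC(=O)Cc1cc(OCc2ccccc2)cc(OCc2ccccc2)c1C(=O)OCc1ccccc1
F4 | step 4 | benzyl 2,4-bis(benzyloxy)-6-[(2-pentyl-1,3-dioxolan-2-yl)methyl]benzoate | CCCCCC1(Cc2cc(OCc3ccccc3)cc(OCc3ccccc3)c2C(=O)OCc2ccccc2)OCCO1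
F5 | step 4 | benzyl 4,6-bis(benzyloxy)-3-iodo-2-[(2-pentyl-1,3-dioxolan-2-yl)methyl]benzoate | CCCCCC1(Cc2c(I)c(OCc3ccccc3)cc(OCc3ccccc3)c2C(=O)OCc2ccccc2)OCCO1
F6 | step 4 | benzyl 4,6-bis(benzyloxy)-3-[5-methoxy-2-(methoxycarbonyl)phenoxy]-2-[(2-pentyl-1,3-dioxolan-2-yl)methyl]benzoate | CCCCCC1(Cc2c(Oc3cc(OC)ccc3C(=O)OC)c(OCc3ccccc3)cc(OCc3ccccc3)c2C(=O)OCc2ccccc2)OCCO1
F7 | step 4 | 2-{4,6-bis(benzyloxy)-3-(benzyloxycarbonyl)-2-[(2-pentyl-1,3-dioxolan-2-yl)methyl]phenoxy}-4-methoxybenzoic acid | CCCCCC1(Cc2c(Oc3cc(OC)ccc3C(=O)O)c(OCc3ccccc3)cc(OCc3ccccc3)c2C(=O)OCc2ccccc2)OCCO1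
F8 | step 6 | benzyl 4,6-bis(benzyloxy)-3-[5-methoxy-2-(methoxycarbamoyl)phenoxy]-2-(2-oxoheptyl)benzoate | CCCCCC(=O)Cc1c(Oc2cc(OC)ccc2C(=O)NOC)c(OCc2ccccc2)cc(OCc2ccccc2)c1C(=O)OCc1ccccc1
F9 | step 6 | benzyl 4,6-bis(benzyloxy)-3-[5-methoxy-2-(methoxycarbamoyl)-3-(2-oxoheptyl)phenoxy]-2-(2-oxoheptyl)benzoate | CCCCCC(=O)Cc1cc(OC)cc(Oc2c(CC(=O)CCCCC)c(C(=O)OCc3ccccc3)c(OCc3ccccc3)cc2OCc2ccccc2)c1C(=O)NOC
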